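**Retrosynthetic overview**

- The two ring esters and the oxirane are installed last: C5 ester by Yamaguchi acylation, C5–OH by SeO2 allylic hydroxylation of the exocyclic methylene, C6 ester by Steglich acylation, oxirane by C6–OH-directed epoxidation of an isopropenyl group.
- Key disconnection C6–C7 (closes the six-membered ring): an aldehyde carbon and the γ-carbon of an allylic phenyl ether, both acceptor carbons, are joined after polarity reversal of the allyl unit (π-allylpalladium → allylindium). This one step forms the ring, sets C6 and C7 and creates the isopropenyl group.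
- The cyclisation precursor is an all-trans 2,3,4-trisubstituted cyclopentanone, made by a three-component coupling (alkenylcopper 1,4-addition, acetaldehyde aldol, in-situ acetylation) on a 4-substituted cyclopentenone.
- That enone comes from (R)-4-silyloxycyclopentenone by alkenylcopper addition and β-elimination.
- Ring order: five-membered ring bought, six-membered ring second (key step), oxirane third.

Assumption: the SMILES defines the target completely; locants in bicyclic names follow octahydro-1H-inden-2-one numbering (C1 side chain, C2 ketone, C4 methylidene, C5/C6 acyloxy, C7 oxiranyl); compounds 1, 3, 7, 9, 19, 22 and 24 are catalogue compounds.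

**Route**

Step 1
Reactants: 1 3-bromobut-3-en-1-ol
Product: 2 [(3-bromobut-3-en-1-yl)oxy](tert-butyl)dimethylsilane
Conditions: TBSCl, imidazole, CH2Cl2, 0 °C → rt
Reagents that add atoms: tert-butyldimethylsilyl chloride, CC(C)(C)[Si](C)(C)Cl
Why: Standard silyl protection of the primary alcohol so that the vinyl bromide can be lithiated; no stereocentre.

Step 2
Reactants: 2 [(3-bromobut-3-en-1-yl)oxy](tert-butyl)dimethylsilane; 3 (4R)-4-{[tert-butyl(dimethyl)silyl]oxy}cyclopent-2-en-1-one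
Product: 6 (4R)-4-(4-{[tert-butyl(dimethyl)silyl]oxy}but-1-en-2-yl)cyclopent-2-en-1-one, via alkenylcopper 4 (not isolated), via silyloxy ketone 5 (not isolated)
Conditions: 2, t-BuLi (2 equiv), Et2O, −78 °C; CuI·PBu3; 3, −78 → −40 °C; aq NH4Cl; then DBU, CH2Cl2, 0 °C (brief)
Reagents that add atoms: none
Why: Halogen–lithium exchange and organocopper 1,4-addition anti to the silyloxy group set the new centre (later C3a), then E1cB loss of silanolate moves the enone (addition–elimination on a 4-silyloxycyclopentenone); DBU contact is kept short because the new centre is doubly allylic.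

Step 3
Reactants: 7 (2E)-3-iodo-2-methylprop-2-en-1-ol
Product: 8 {[(2E)-3-iodo-2-methylprop-2-en-1-yl]oxy}benzene
Conditions: PhOH, PPh3, DIAD, THF, 0 °C → rt
Reagents that add atoms: phenol, Oc1ccccc1
Why: Mitsunobu etherification of the primary allylic alcohol; the phenyl ether survives organometallic steps and is later the leaving group for π-allylpalladium formation; alkene geometry unchanged.

Step 4
Reactants: 8 {[(2E)-3-iodo-2-methylprop-2-en-1-yl]oxy}benzene; 6 (4R)-4-(4-{[tert-butyl(dimethyl)silyl]oxy}but-1-en-2-yl)cyclopent-2-en-1-one; 9 acetaldehyde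
Product: 13 (1S)-1-[(1S,2S,3R)-3-(4-{[tert-butyl(dimethyl)silyl]oxy}but-1-en-2-yl)-2-[(1E)-2-methyl-3-phenoxyprop-1-en-1-yl]-5-oxocyclopentyl]ethyl acetate, via alkenylcopper 10 (not isolated), via copper enolate 11 (not isolated), via copper aldolate 12 (not isolated)
Conditions: 8, t-BuLi (2 equiv), Et2O, −78 °C; CuI·PBu3; 6, −78 °C; 9 (3 equiv), −78 °C; Ac2O, −78 → −20 °C; aq NH4Cl
Reagents that add atoms: acetic anhydride, CC(=O)OC(C)=O
Why: Noyori-type three-component coupling: 1,4-addition anti to the C4 substituent, aldehyde capture anti to the new C3 substituent (all-trans ring), carbinol centre (S) from the closed Zimmerman–Traxler chair of the E(O)-enolate (anti aldol, modest selectivity expected, minor epimer removed here), and the aldolate is acetylated before retro-aldol can occur.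

Step 5
Reactants: 13 (the silyl ether acetate of step 4)
Product: 14 (1S)-1-[(1S,2S,3R)-3-(4-hydroxybut-1-en-2-yl)-2-[(1E)-2-methyl-3-phenoxyprop-1-en-1-yl]-5-oxocyclopentyl]ethyl acetate
Conditions: HF·pyridine, THF/pyridine, 0 °C
Reagents that add atoms: none
Why: Fluoride desilylation of the primary TBS ether under non-basic conditions that spare the β-acetoxy ketone; no stereocentre touched.

Step 6
Reactants: 14 (the primary alcohol of step 5)
Product: 15 (1S)-1-[(1S,2S,3R)-2-[(1E)-2-methyl-3-phenoxyprop-1-en-1-yl]-5-oxo-3-(4-oxobut-1-en-2-yl)cyclopentyl]ethyl acetate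
Conditions: Dess–Martin periodinane, pyridine, CH2Cl2, 0 °C; used at once
Reagents that add atoms: none
Why: Dess–Martin oxidation is neutral enough to give the β,γ-unsaturated aldehyde without conjugation or acetate elimination.

Step 7 (key step)
Reactants: 15 (the keto aldehyde of step 6)
Product: 17 (1S)-1-[(1S,3aR,6S,7R,7aR)-6-hydroxy-4-methylidene-2-oxo-7-(prop-1-en-2-yl)octahydro-1H-inden-1-yl]ethyl acetate, via allylindium 16 (not isolated)
Conditions: Pd(PPh3)4 (5 mol %), InI (1.5 equiv), THF, rt; aq NH4Cl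
Reagents that add atoms: none
Why: Pd-catalysed umpolung allylation (Tamaru–Araki type, Barbier-like): zerovalent palladium ionises the allyl phenyl ether, InI reduces the electrophilic π-allylpalladium to a nucleophilic allylindium, and its γ-carbon adds to the aldehyde (far more reactive than the ketone) through a closed chair fused to the forming chair, with tether, new isopropenyl group and O–In all equatorial, giving the trans-fused ring with 6-OH and 7-isopropenyl trans-diequatorial.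

Step 8
Reactants: 17 (the homoallylic alcohol of step 7)
Product: 18 (1S)-1-[(1S,3aR,6S,7S,7aR)-6-hydroxy-4-methylidene-7-[(2S)-2-methyloxiran-2-yl]-2-oxooctahydro-1H-inden-1-yl]ethyl acetate
Conditions: VO(acac)2 (5 mol %), t-BuOOH (1.5 equiv), CH2Cl2, 0 °C → rt
Reagents that add atoms: tert-butyl hydroperoxide, CC(C)(C)OO
Why: Hydroxyl-directed vanadium epoxidation of a homoallylic alcohol (Sharpless–Mihelich type): the equatorial C6–O–V is gauche to the isopropenyl group and delivers oxygen to its C6-side face in the rotamer with =CH2 eclipsing C7–H, which gives the (2S)-oxirane; the exocyclic methylene is anti-periplanar to the C6–O bond and cannot be reached.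

Step 9
Reactants: 18 (the epoxy alcohol of step 8); 19 (2R)-2-methylbutanoic acid
Product: 20 (1S,3aR,6S,7S,7aR)-1-[(1S)-1-(acetyloxy)ethyl]-4-methylidene-7-[(2S)-2-methyloxiran-2-yl]-2-oxooctahydro-1H-inden-6-yl (2R)-2-methylbutanoate
Conditions: DCC, DMAP (cat.), CH2Cl2, 0 °C → rt
Reagents that add atoms: none
Why: Steglich esterification of the equatorial secondary alcohol; no new stereocentre, and low temperature protects the α-centre of the acid.

Step 10
Reactants: 20 (the C6 ester of step 9)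
Product: 21 (1S,3aR,5S,6R,7S,7aR)-1-[(1S)-1-(acetyloxy)ethyl]-5-hydroxy-4-methylidene-7-[(2S)-2-methyloxiran-2-yl]-2-oxooctahydro-1H-inden-6-yl (2R)-2-methylbutanoate
Conditions: SeO2 (0.5 equiv), t-BuOOH (3 equiv), CH2Cl2, 0 °C → rt
Reagents that add atoms: selenium dioxide, O=[Se]=O; tert-butyl hydroperoxide, CC(C)(C)OO
Why: Riley/Sharpless allylic hydroxylation (ene reaction then [2,3]-shift) of the only remaining alkene: the ring CH2 (C5) is preferred over the tertiary ring-fusion C–H, and oxygen is returned axially, which is the 5S alcohol cis to the C6 ester.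

Step 11
Reactants: 22 (2S)-1-chloro-1-oxopropan-2-yl acetate
Product: 23 (2S)-3-oxobutan-2-yl acetate
Conditions: MeMgBr (1.0 equiv), Fe(acac)3 (3 mol %), THF, −78 °C
Reagents that add atoms: methylmagnesium bromide, C[Mg]Br
Why: Iron-catalysed acyl chloride–Grignard ketone synthesis (Fürstner type) is faster than attack on the acetate or the product ketone; the lactate stereocentre is not touched.

Step 12
Reactants: 23 (2S)-3-oxobutan-2-yl acetate; 24 tert-butyl (triphenylphosphoranylidene)acetate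
Product: 25 tert-butyl (2E,4S)-4-(acetyloxy)-3-methylpent-2-enoate
Conditions: toluene, 90 °C
Reagents that add atoms: none
Why: Wittig olefination with a stabilised ylide under base-free conditions (no racemisation); the ester ends trans to the bulkier branched substituent (E), and the minor Z isomer is removed.

Step 13
Reactants: 25 (the tert-butyl ester of step 12)
Product: 26 (2E,4S)-4-(acetyloxy)-3-methylpent-2-enoic acid
Conditions: CF3CO2H, CH2Cl2, 0 °C → rt
Reagents that add atoms: none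
Why: Acidolysis of the tert-butyl ester (E1 loss of isobutene) leaves the acetate and the alkene geometry intact.

Step 14
Reactants: 21 (the C5 alcohol of step 10); 26 (2E,4S)-4-(acetyloxy)-3-methylpent-2-enoic acid
Product: 28 (1S,3aR,5S,6R,7S,7aR)-1-[(1S)-1-(acetyloxy)ethyl]-4-methylidene-6-{[(2R)-2-methylbutanoyl]oxy}-7-[(2S)-2-methyloxiran-2-yl]-2-oxooctahydro-1H-inden-5-yl (2E,4S)-4-(acetyloxy)-3-methylpent-2-enoate, via mixed anhydride 27 (not isolated)
Conditions: 26, 2,4,6-trichlorobenzoyl chloride, Et3N, THF, rt; then 21, DMAP, toluene, rt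
Reagents that add atoms: none
Why: Yamaguchi esterification acylates the hindered axial allylic alcohol with retention at C5 under conditions mild enough for the β-acetoxy ketone and the oxirane.

**Compound list**

1 | 3-bromobut-3-en-1-ol | C=C(Br)CCO | starting material
2 | [(3-bromobut-3-en-1-yl)oxy](tert-butyl)dimethylsilane | C=C(Br)CCO[Si](C)(C)C(C)(C)C | intermediate
3 | (4R)-4-{[tert-butyl(dimethyl)silyl]oxy}cyclopent-2-en-1-one | O=C1C=C[C@H](O[Si](C)(C)C(C)(C)C)C1 | starting material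
4 | (4-{[tert-butyl(dimethyl)silyl]oxy}but-1-en-2-yl)copper, PBu3 complex | C=C([Cu])CCO[Si](C)(C)C(C)(C)C | intermediate
5 | (3S,4R)-3-(4-{[tert-butyl(dimethyl)silyl]oxy}but-1-en-2-yl)-4-{[tert-butyl(dimethyl)silyl]oxy}cyclopentan-1-one | O=C1C[C@@H](C(=C)CCO[Si](C)(C)C(C)(C)C)[C@H](O[Si](C)(C)C(C)(C)C)C1 | intermediate
6 | (4R)-4-(4-{[tert-butyl(dimethyl)silyl]oxy}but-1-en-2-yl)cyclopent-2-en-1-one | C=C(CCO[Si](C)(C)C(C)(C)C)[C@@H]1CC(=O)C=C1 | intermediate
7 | (2E)-3-iodo-2-methylprop-2-en-1-ol | OC/C(C)=C/I | starting material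
8 | {[(2E)-3-iodo-2-methylprop-2-en-1-yl]oxy}benzene | I/C=C(/COc1ccccc1)C | intermediate
9 | acetaldehyde | CC=O | starting material
10 | [(1E)-2-methyl-3-phenoxyprop-1-en-1-yl]copper, PBu3 complex | [Cu]/C=C(/COc1ccccc1)C | intermediate
11 | copper (3S,4R)-4-(4-{[tert-butyl(dimethyl)silyl]oxy}but-1-en-2-yl)-3-[(1E)-2-methyl-3-phenoxyprop-1-en-1-yl]cyclopent-1-en-1-olate | C=C(CCO[Si](C)(C)C(C)(C)C)[C@@H]1CC(O[Cu])=C[C@H]1/C=C(/COc2ccccc2)C | intermediate
12 | copper (1S)-1-[(1S,2S,3R)-3-(4-{[tert-butyl(dimethyl)silyl]oxy}but-1-en-2-yl)-2-[(1E)-2-methyl-3-phenoxyprop-1-en-1-yl]-5-oxocyclopentyl]ethan-1-olate | C=C(CCO[Si](C)(C)C(C)(C)C)[C@@H]1CC(=O)[C@H]([C@H](C)O[Cu])[C@H]1/C=C(/COc2ccccc2)C | intermediate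
13 | (1S)-1-[(1S,2S,3R)-3-(4-{[tert-butyl(dimethyl)silyl]oxy}but-1-en-2-yl)-2-[(1E)-2-methyl-3-phenoxyprop-1-en-1-yl]-5-oxocyclopentyl]ethyl acetate | C=C(CCO[Si](C)(C)C(C)(C)C)[C@@H]1CC(=O)[C@H]([C@H](C)OC(C)=O)[C@H]1/C=C(/COc2ccccc2)C | intermediate
14 | (1S)-1-[(1S,2S,3R)-3-(4-hydroxybut-1-en-2-yl)-2-[(1E)-2-methyl-3-phenoxyprop-1-en-1-yl]-5-oxocyclopentyl]ethyl acetate | C=C(CCO)[C@@H]1CC(=O)[C@H]([C@H](C)OC(C)=O)[C@H]1/C=C(/COc2ccccc2)C | intermediate
15 | (1S)-1-[(1S,2S,3R)-2-[(1E)-2-methyl-3-phenoxyprop-1-en-1-yl]-5-oxo-3-(4-oxobut-1-en-2-yl)cyclopentyl]ethyl acetate | C=C(CC=O)[C@@H]1CC(=O)[C@H]([C@H](C)OC(C)=O)[C@H]1/C=C(/COc2ccccc2)C | intermediate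
16 | allylindium from 15: iodo(phenoxy)[(2E)-2-methyl-3-{(1S,2S,5R)-2-[(1S)-1-(acetyloxy)ethyl]-3-oxo-5-(4-oxobut-1-en-2-yl)cyclopentyl}prop-2-en-1-yl]indium | C=C(CC=O)[C@@H]1CC(=O)[C@H]([C@H](C)OC(C)=O)[C@H]1/C=C(/C[In](I)Oc2ccccc2)C | intermediate
17 | (1S)-1-[(1S,3aR,6S,7R,7aR)-6-hydroxy-4-methylidene-2-oxo-7-(prop-1-en-2-yl)octahydro-1H-inden-1-yl]ethyl acetate | C=C1[C@@H]2CC(=O)[C@H]([C@H](C)OC(C)=O)[C@H]2[C@H](C(C)=C)[C@@H](O)C1 | intermediate
18 | (1S)-1-[(1S,3aR,6S,7S,7aR)-6-hydroxy-4-methylidene-7-[(2S)-2-methyloxiran-2-yl]-2-oxooctahydro-1H-inden-1-yl]ethyl acetate | C=C1[C@@H]2CC(=O)[C@H]([C@H](C)OC(C)=O)[C@H]2[C@H]([C@@]2(C)CO2)[C@@H](O)C1 | intermediate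
19 | (2R)-2-methylbutanoic acid | CC[C@@H](C)C(=O)O | starting material
20 | (1S,3aR,6S,7S,7aR)-1-[(1S)-1-(acetyloxy)ethyl]-4-methylidene-7-[(2S)-2-methyloxiran-2-yl]-2-oxooctahydro-1H-inden-6-yl (2R)-2-methylbutanoate | C=C1[C@@H]2CC(=O)[C@H]([C@H](C)OC(C)=O)[C@H]2[C@H]([C@@]2(C)CO2)[C@@H](OC(=O)[C@H](C)CC)C1 | intermediate
21 | (1S,3aR,5S,6R,7S,7aR)-1-[(1S)-1-(acetyloxy)ethyl]-5-hydroxy-4-methylidene-7-[(2S)-2-methyloxiran-2-yl]-2-oxooctahydro-1H-inden-6-yl (2R)-2-methylbutanoate | C=C1[C@@H]2CC(=O)[C@H]([C@H](C)OC(C)=O)[C@H]2[C@H]([C@@]2(C)CO2)[C@@H](OC(=O)[C@H](C)CC)[C@H]1O | intermediate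
22 | (2S)-1-chloro-1-oxopropan-2-yl acetate | ClC(=O)[C@H](C)OC(C)=O | starting material
23 | (2S)-3-oxobutan-2-yl acetate | CC(=O)[C@H](C)OC(C)=O | intermediate
24 | tert-butyl (triphenylphosphoranylidene)acetate | CC(C)(C)OC(=O)C=P(c1ccccc1)(c1ccccc1)c1ccccc1 | starting material
25 | tert-butyl (2E,4S)-4-(acetyloxy)-3-methylpent-2-enoate | CC(C)(C)OC(=O)/C=C(\C)[C@H](C)OC(C)=O | intermediate
26 | (2E,4S)-4-(acetyloxy)-3-methylpent-2-enoic acid | OC(=O)/C=C(\C)[C@H](C)OC(C)=O | intermediate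
27 | (2E,4S)-4-(acetyloxy)-3-methylpent-2-enoic 2,4,6-trichlorobenzoic anhydride | O=C(OC(=O)/C=C(\C)[C@H](C)OC(C)=O)c1c(Cl)cc(Cl)cc1Cl | intermediate
28 | (1S,3aR,5S,6R,7S,7aR)-1-[(1S)-1-(acetyloxy)ethyl]-4-methylidene-6-{[(2R)-2-methylbutanoyl]oxy}-7-[(2S)-2-methyloxiran-2-yl]-2-oxooctahydro-1H-inden-5-yl (2E,4S)-4-(acetyloxy)-3-methylpent-2-enoate | C=C1[C@@H]2CC(=O)[C@H]([C@H](C)OC(C)=O)[C@H]2[C@H]([C@@]2(C)CO2)[C@@H](OC(=O)[C@H](C)CC)[C@H]1OC(=O)/C=C(\C)[C@H](C)OC(C)=O | target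

**Step count and risks**

Total step count: 14. Longest linear sequence: 10 steps (steps 1, 2, 4, 5, 6, 7, 8, 9, 10, 14).

Steps most likely to fail:

- **Step 7 (umpolung ring closure).** The allylindium may protonate, the sensitive aldehyde may conjugate before closure, or the trans-fused closure may be slow. The fallback gives up polarity reversal for a Lewis-acid carbonyl-ene closure of the citronellal-to-isopulegol kind. It sets out from 6: copper-catalysed 1,4-addition of commercial 2-methylprop-1-enylmagnesium bromide with the same trapping by 9 and Ac2O gives (1S)-1-[(1S,2S,3R)-3-(4-{[tert-butyl(dimethyl)silyl]oxy}but-1-en-2-yl)-2-(2-methylprop-1-en-1-yl)-5-oxocyclopentyl]ethyl acetate F1. HF·pyridine gives the primary alcohol (1S)-1-[(1S,2S,3R)-3-(4-hydroxybut-1-en-2-yl)-2-(2-methylprop-1-en-1-yl)-5-oxocyclopentyl]ethyl acetate F2, and Dess–Martin oxidation gives the aldehyde (1S)-1-[(1S,2S,3R)-2-(2-methylprop-1-en-1-yl)-5-oxo-3-(4-oxobut-1-en-2-yl)cyclopentyl]ethyl acetate F3. Me2AlCl in CH2Cl2 at −78 °C then closes the ring through the same all-equatorial chair and the route is rejoined at 17.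

- **Step 10 (SeO2 allylic hydroxylation).** The hydroxyl may come in equatorial, over-oxidise to the enone, or the oxirane may suffer. The fallback changes how C5 is set: oxidation level first, configuration by inversion. It sets out from 20: the crude SeO2/t-BuOOH product (either epimer) is taken on with MnO2 to the enone (1S,3aR,6R,7S,7aR)-1-[(1S)-1-(acetyloxy)ethyl]-4-methylidene-7-[(2S)-2-methyloxiran-2-yl]-2,5-dioxooctahydro-1H-inden-6-yl (2R)-2-methylbutanoate F4. NaBH4/CeCl3 at −78 °C (axial hydride attack) gives the equatorial alcohol (1S,3aR,5R,6R,7S,7aR)-1-[(1S)-1-(acetyloxy)ethyl]-5-hydroxy-4-methylidene-7-[(2S)-2-methyloxiran-2-yl]-2-oxooctahydro-1H-inden-6-yl (2R)-2-methylbutanoate F5. Mitsunobu esterification of F5 with 26 (PPh3, DIAD) inverts C5 and rejoins the route at 28, replacing step 14.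

- **Step 4 (three-component coupling).** The carbinol centre may form with poor selectivity, or the aldolate may revert or eliminate before acetylation. The fallback separates the events and uses a boron aldol. It sets out from 6 and 8: the same alkenylcopper addition is quenched with Me3SiCl to give the silyl enol ether tert-butyl(dimethyl){[3-[(1R,2S)-2-[(1E)-2-methyl-3-phenoxyprop-1-en-1-yl]-4-[(trimethylsilyl)oxy]cyclopent-3-en-1-yl]but-3-en-1-yl]oxy}silane F6. MeLi, then (c-Hex)2BCl and 9 at −78 °C, give through the closed boron chair the anti aldol (2S,3S,4R)-4-(4-{[tert-butyl(dimethyl)silyl]oxy}but-1-en-2-yl)-2-[(1S)-1-hydroxyethyl]-3-[(1E)-2-methyl-3-phenoxyprop-1-en-1-yl]cyclopentan-1-one F7. Ac2O/pyridine/DMAP at 0 °C then rejoins the route at 13.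

**Further compounds**

F1 | step 7 | (1S)-1-[(1S,2S,3R)-3-(4-{[tert-butyl(dimethyl)silyl]oxy}but-1-en-2-yl)-2-(2-methylprop-1-en-1-yl)-5-oxocyclopentyl]ethyl acetate | C=C(CCO[Si](C)(C)C(C)(C)C)[C@@H]1CC(=O)[C@H]([C@H](C)OC(C)=O)[C@H]1C=C(C)C
F2 | step 7 | (1S)-1-[(1S,2S,3R)-3-(4-hydroxybut-1-en-2-yl)-2-(2-methylprop-1-en-1-yl)-5-oxocyclopentyl]ethyl acetate | C=C(CCO)[C@@H]1CC(=O)[C@H]([C@H](C)OC(C)=O)[C@H]1C=C(C)C
F3 | step 7 | (1S)-1-[(1S,2S,3R)-2-(2-methylprop-1-en-1-yl)-5-oxo-3-(4-oxobut-1-en-2-yl)cyclopentyl]ethyl acetate | C=C(CC=O)[C@@H]1CC(=O)[C@H]([C@H](C)OC(C)=O)[C@H]1C=C(C)C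
F4 | step 10 | (1S,3aR,6R,7S,7aR)-1-[(1S)-1-(acetyloxy)ethyl]-4-methylidene-7-[(2S)-2-methyloxiran-2-yl]-2,5-dioxooctahydro-1H-inden-6-yl (2R)-2-methylbutanoate | C=C1[C@@H]2CC(=O)[C@H]([C@H](C)OC(C)=O)[C@H]2[C@H]([C@@]2(C)CO2)[C@@H](OC(=O)[C@H](C)CC)C1=O
F5 | step 10 | (1S,3aR,5R,6R,7S,7aR)-1-[(1S)-1-(acetyloxy)ethyl]-5-hydroxy-4-methylidene-7-[(2S)-2-methyloxiran-2-yl]-2-oxooctahydro-1H-inden-6-yl (2R)-2-methylbutanoate | C=C1[C@@H]2CC(=O)[C@H]([C@H](C)OC(C)=O)[C@H]2[C@H]([C@@]2(C)CO2)[C@@H](OC(=O)[C@H](C)CC)[C@@H]1O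
F6 | step 4 | tert-butyl(dimethyl){[3-[(1R,2S)-2-[(1E)-2-methyl-3-phenoxyprop-1-en-1-yl]-4-[(trimethylsilyl)oxy]cyclopent-3-en-1-yl]but-3-en-1-yl]oxy}silane | C=C(CCO[Si](C)(C)C(C)(C)C)[C@@H]1CC(O[Si](C)(C)C)=C[C@H]1/C=C(/COc2ccccc2)C
F7 | step 4 | (2S,3S,4R)-4-(4-{[tert-butyl(dimethyl)silyl]oxy}but-1-en-2-yl)-2-[(1S)-1-hydroxyethyl]-3-[(1E)-2-methyl-3-phenoxyprop-1-en-1-yl]cyclopentan-1-one | C=C(CCO[Si](C)(C)C(C)(C)C)[C@@H]1CC(=O)[C@H]([C@H](C)O)[C@H]1/C=C(/COc2ccccc2)C
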